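**Plan**

- Retrosynthesis: the C4–C4a aryl ketone bond of the chromanone is cut first (Friedel–Crafts acylation). Ring A is then cut at C5–C6, C7–C8 and C4a–C5 into a 3-alkoxy-2-prenylcyclobutenone (four ring carbons, as its vinylketene) and a chiral siloxyalkyne (two ring carbons).
- Enabling feature: ring A (C4a, C5, C6, C7, C8, C8a) is fully substituted. Oxygen sits at C5, C7 and C8a (free OH, OMe, ring ether O1) and alternates with carbon at C4a, C6 and C8. This 1,3,5-trioxygenation maps onto a ketene C=O (C5–OH), an alkyne O–Si (O7) and the cyclobutenone O-alkyl group (O1, already bonded to C2).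
- Forward order: the cyclobutenone fragment (ynol ether plus ketene, then Mitsunobu etherification) and the siloxyalkyne fragment (Evans alkylation, ynolate silylation) are joined by the benzannulation that creates ring A. The pyranone ring then closes by C4–C4a acylation. Desilylation and methylation at O7 and release of the acid finish the route.
- Stereochemistry: C2 and C3 come from methyl (R)-3-hydroxybutanoate (anti-selective Fráter–Seebach methylation, then Mitsunobu inversion at the carbinol carbon to the syn ether, which becomes the cis-2,3-dimethyl pattern). The side-chain centre comes from an Evans alkylation. The key step makes no stereocentre.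

Key step: step 10

Remark on the chemistry: the two ring methyl groups of the target are cis, (2S,3R), an arrangement that base would epimerise to trans, so every step after the pyranone ring exists is kept neutral or weakly acidic. Ketene is taken as the gas obtained by cracking diketene.

**Route**

Step 1
Reactants: 1 ethoxyacetylene; 2 prenyl bromide (1-bromo-3-methylbut-2-ene)
Product: 4 1-ethoxy-5-methylhex-4-en-1-yne, via lithium ethoxyacetylide 3 (not isolated)
Conditions: n-BuLi, THF, −78 °C; then 2, DMPU, −78 °C → rt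
Reagents that add atoms: none
Why: Acetylide alkylation: the lithiated ynol ether is a hard, unhindered carbon nucleophile that should displace the primary allylic bromide by SN2 at its CH2 end in the dipolar cosolvent.

Step 2
Reactants: 4 1-ethoxy-5-methylhex-4-en-1-yne
Product: 5 3-ethoxy-2-(3-methylbut-2-en-1-yl)cyclobut-2-en-1-one
Conditions: ketene (gas, from cracking of diketene), CH2Cl2, −20 °C → rt
Reagents that add atoms: ketene, C=C=O
Why: Ketene–ynol ether [2+2] cycloaddition: the ynol ether carbon β to oxygen is the nucleophile for the ketene carbonyl carbon, which places prenyl at C2 and ethoxy at C3, and unactivated ketene should leave the trisubstituted alkene untouched.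

Step 3
Reactants: 5 3-ethoxy-2-(3-methylbut-2-en-1-yl)cyclobut-2-en-1-one
Product: 6 3-hydroxy-2-(3-methylbut-2-en-1-yl)cyclobut-2-en-1-one
Conditions: 1 M aq HCl, THF, 0 °C → rt
Reagents that add atoms: water, O
Why: Acid hydrolysis of a vinylogous ester (water adds at C3, ethanol leaves) should give the cyclobutane-1,3-dione as its strongly acidic enol under conditions too mild to hydrate the prenyl alkene.

Step 4
Reactants: 7 methyl (3R)-3-hydroxybutanoate
Product: 9 methyl (2R,3R)-3-hydroxy-2-methylbutanoate, via dilithium alkoxide enolate 8 (not isolated)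
Conditions: LiN(iPr)2 (2.2 equiv), THF, −78 → −20 °C; then MeI, DMPU, −78 → 0 °C
Reagents that add atoms: iodomethane, CI
Why: Fráter–Seebach alkylation: the chelated dilithio alkoxide enolate is methylated on the face of the six-membered chelate opposite the carbinol methyl group, so the existing (3R) centre should set the new C2 centre as (2R), the anti isomer.

Step 5
Reactants: 6 3-hydroxy-2-(3-methylbut-2-en-1-yl)cyclobut-2-en-1-one; 9 methyl (2R,3R)-3-hydroxy-2-methylbutanoate
Product: 11 methyl (2R,3S)-2-methyl-3-{[2-(3-methylbut-2-en-1-yl)-3-oxocyclobut-1-en-1-yl]oxy}butanoate, via alkoxyphosphonium cyclobutenolate 10 (not isolated)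
Conditions: PPh3, iPrO2CN=NCO2iPr (DIAD), toluene, 0 °C → rt
Reagents that add atoms: none
Why: Mitsunobu etherification: the cyclobutenolone is a vinylogous carboxylic acid with two equivalent oxygens, acidic enough to protonate the betaine and too weakly basic to favour elimination, and its oxygen should displace the oxyphosphonium group with SN2 inversion, turning the (2R,3R) anti alcohol into the (2R,3S) syn enol ether.

Step 6
Reactants: 12 (4S)-4-benzyl-1,3-oxazolidin-2-one; 13 heptanoyl chloride
Product: 15 (4S)-4-benzyl-3-heptanoyl-1,3-oxazolidin-2-one, via N-lithio oxazolidinone 14 (not isolated)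
Conditions: n-BuLi, THF, −78 °C; then 13, −78 → 0 °C
Reagents that add atoms: none
Why: N-Acylation of the lithiated oxazolidinone with an acid chloride, the standard loading of an Evans auxiliary.

Step 7
Reactants: 15 (4S)-4-benzyl-3-heptanoyl-1,3-oxazolidin-2-one; 16 tert-butyl bromoacetate
Product: 18 tert-butyl (3R)-3-{[(4S)-4-benzyl-2-oxo-1,3-oxazolidin-3-yl]carbonyl}octanoate, via sodium Z-enolate 17 (not isolated)
Conditions: NaN(SiMe3)2, THF, −78 °C; then 16, −78 → −40 °C
Reagents that add atoms: none
Why: Evans asymmetric alkylation: the chelated sodium Z-enolate is shielded on one face by the benzyl group, so the reactive α-bromo ester should enter from the other face and set the (R) centre that becomes C3 of the octanoate arm.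

Step 8
Reactants: 18 tert-butyl (3R)-3-{[(4S)-4-benzyl-2-oxo-1,3-oxazolidin-3-yl]carbonyl}octanoate
Product: 19 4-tert-butyl 1-methyl (2R)-2-pentylbutanedioate
Conditions: MeMgBr, MeOH, CH2Cl2, 0 °C; then 1 M aq HCl
Reagents that add atoms: methanol, CO
Why: Transesterification of the N-acyloxazolidinone with bromomagnesium methoxide: magnesium chelation activates the exocyclic carbonyl, the auxiliary leaves as its anion, the tert-butyl ester is inert to methoxide at 0 °C and the weakly basic medium should not epimerise the α-centre.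

Step 9
Reactants: 19 4-tert-butyl 1-methyl (2R)-2-pentylbutanedioate
Product: 22 tert-butyl (3R)-3-{[tri(propan-2-yl)silyl]oxyethynyl}octanoate, via lithium dibromoenolate 20 (not isolated), via lithium ynolate 21 (not isolated)
Conditions: CH2Br2, lithium 2,2,6,6-tetramethylpiperidide, THF, −78 °C, then 19; LiN(SiMe3)2, then n-BuLi, −78 → 0 °C; iPr3SiCl, −78 °C → rt
Reagents that add atoms: dibromomethane, BrCBr; chlorotri(propan-2-yl)silane, CC(C)[Si](Cl)(C(C)C)C(C)C
Why: Kowalski ester homologation intercepted at the ynolate: LiCHBr2 adds to the methyl ester (the tert-butyl ester is too hindered to compete at −78 °C), the derived dibromoenolate undergoes Br/Li exchange and the carbenoid rearranges by 1,2-shift of the stereogenic carbon with retention, and the bulky silyl chloride then traps the ynolate on oxygen.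

Step 10
Reactants: 11 methyl (2R,3S)-2-methyl-3-{[2-(3-methylbut-2-en-1-yl)-3-oxocyclobut-1-en-1-yl]oxy}butanoate; 22 tert-butyl (3R)-3-{[tri(propan-2-yl)silyl]oxyethynyl}octanoate
Product: 27 methyl (2R,3S)-3-{4-[(3R)-1-tert-butoxy-1-oxooctan-3-yl]-5-hydroxy-2-(3-methylbut-2-en-1-yl)-3-[(triisopropylsilyl)oxy]phenoxy}-2-methylbutanoate, via vinylketene 23 (not isolated), via vinylcyclobutenone 24 (not isolated), via dienylketene 25 (not isolated), via cyclohexadienone 26 (not isolated)
Conditions: toluene, 110 °C, sealed tube, 22 (1.3 equiv)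
Reagents that add atoms: none
Why: Heating opens cyclobutenone 11 by 4π-electrocyclic cleavage of its C(=O)–CH2 bond to vinylketene 23, whose ketene C=C adds siloxyalkyne 22 in a [2+2] cycloaddition (new bonds C5–C6 and C7–C8, chromanone numbering) to give the 4-vinylcyclobutenone 24; a second 4π opening gives dienylketene 25, which closes by thermal disrotatory 6π-electrocyclisation between the ketene carbon and the terminal CH2 (bond C4a–C5) to cyclohexadienone 26, and this tautomerises to the phenol. The closest known reaction is the Danheiser benzannulation of cyclobutenones with siloxyalkynes to resorcinol monosilyl ethers; here the alkoxy group on the cyclobutenone supplies the third oxygen. Ring A is the only ring formed, and it closes in the 6π step as an all-carbon six-membered electrocyclic closure made irreversible by aromatisation. No stereocentre is created (the quaternary carbon of 24 is lost again on ring opening), and the three existing centres only see neutral hot toluene. The step needs one regiochemical outcome in the [2+2], and the polarisation of the siloxyalkyne secures it: the alkyne carbon β to oxygen is the nucleophile for the ketene carbonyl carbon, so the octanoate arm ends between C5–OH and C7–OSi, while the far higher nucleophilicity of the ynol ether keeps the ketene away from the prenyl double bond.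

Step 11
Reactants: 27 methyl (2R,3S)-3-{4-[(3R)-1-tert-butoxy-1-oxooctan-3-yl]-5-hydroxy-2-(3-methylbut-2-en-1-yl)-3-[(triisopropylsilyl)oxy]phenoxy}-2-methylbutanoate
Product: 29 (2R,3S)-3-{4-[(3R)-1-tert-butoxy-1-oxooctan-3-yl]-5-hydroxy-2-(3-methylbut-2-en-1-yl)-3-[(triisopropylsilyl)oxy]phenoxy}-2-methylbutanoic acid, via trimethylstannyl ester 28 (not isolated)
Conditions: Me3SnOH, ClCH2CH2Cl, 70 °C; then dilute aq HCl wash
Reagents that add atoms: trimethyltin hydroxide, C[Sn](C)(C)O
Why: Me3SnOH-mediated ester hydrolysis: the neutral tin hydroxide should cleave the methyl ester through its stannyl ester while leaving the tert-butyl ester and the hindered aryl silyl ether intact, without the α-epimerisation or β-aryloxy elimination that hydroxide bases could cause.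

Step 12
Reactants: 29 (2R,3S)-3-{4-[(3R)-1-tert-butoxy-1-oxooctan-3-yl]-5-hydroxy-2-(3-methylbut-2-en-1-yl)-3-[(triisopropylsilyl)oxy]phenoxy}-2-methylbutanoic acid
Product: 31 tert-butyl (3R)-3-{(2S,3R)-5-hydroxy-2,3-dimethyl-8-(3-methylbut-2-en-1-yl)-4-oxo-7-[(triisopropylsilyl)oxy]-3,4-dihydro-2H-chromen-6-yl}octanoate, via mixed trifluoroacetic anhydride 30 (not isolated)
Conditions: (CF3CO)2O, CH2Cl2, 0 °C; then aq NaHCO3
Reagents that add atoms: none
Why: Intramolecular Friedel–Crafts acylation through the mixed anhydride: C4a is the only unsubstituted ring carbon and is activated by ortho OH, ortho O-alkyl and para OSi, so the six-membered pyranone ring (bond C4–C4a) should close at 0 °C before the little trifluoroacetic acid formed can attack the tert-butyl ester or the prenyl group, and no stereocentre is touched.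

Step 13
Reactants: 31 tert-butyl (3R)-3-{(2S,3R)-5-hydroxy-2,3-dimethyl-8-(3-methylbut-2-en-1-yl)-4-oxo-7-[(triisopropylsilyl)oxy]-3,4-dihydro-2H-chromen-6-yl}octanoate
Product: 32 tert-butyl (3R)-3-[(2S,3R)-5,7-dihydroxy-2,3-dimethyl-8-(3-methylbut-2-en-1-yl)-4-oxo-3,4-dihydro-2H-chromen-6-yl]octanoate
Conditions: Bu4NF, AcOH (1:1), THF, 0 °C
Reagents that add atoms: none
Why: Fluoride-mediated cleavage of an aryl silyl ether activated by the para carbonyl group; buffering with acetic acid keeps the medium non-basic so that the cis-2,3-dimethyl arrangement should not epimerise by enolisation or retro-oxa-Michael opening.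

Step 14
Reactants: 32 tert-butyl (3R)-3-[(2S,3R)-5,7-dihydroxy-2,3-dimethyl-8-(3-methylbut-2-en-1-yl)-4-oxo-3,4-dihydro-2H-chromen-6-yl]octanoate
Product: 33 tert-butyl (3R)-3-[(2S,3R)-5-hydroxy-7-methoxy-2,3-dimethyl-8-(3-methylbut-2-en-1-yl)-4-oxo-3,4-dihydro-2H-chromen-6-yl]octanoate
Conditions: Me3SiCHN2, MeOH–toluene, 0 °C → rt
Reagents that add atoms: (trimethylsilyl)diazomethane, C[Si](C)(C)C=[N+]=[N-]
Why: Chemoselective O-methylation with a diazomethane equivalent: the 7-OH is a vinylogous acid para to the C4 carbonyl and should react under neutral conditions, whereas the 5-OH is held in the hydrogen bond to C4=O and no free carboxylic acid is present yet.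

Step 15
Reactants: 33 tert-butyl (3R)-3-[(2S,3R)-5-hydroxy-7-methoxy-2,3-dimethyl-8-(3-methylbut-2-en-1-yl)-4-oxo-3,4-dihydro-2H-chromen-6-yl]octanoate
Product: 34 (3R)-3-[(2S,3R)-5-hydroxy-7-methoxy-2,3-dimethyl-8-(3-methylbut-2-en-1-yl)-4-oxo-3,4-dihydro-2H-chromen-6-yl]octanoic acid
Conditions: 85% aq H3PO4, toluene, rt
Reagents that add atoms: none
Why: Acid-promoted cleavage of the tert-butyl ester by loss of the tert-butyl cation as isobutene; two-phase aqueous phosphoric acid is chosen as a weak, non-nucleophilic acid that should spare the prenyl double bond, the enolisable cis-configured C3 centre and the aryl ethers.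

**Compound list**

1 | ethoxyacetylene | CCOC#C | starting material
2 | prenyl bromide (1-bromo-3-methylbut-2-ene) | CC(C)=CCBr | starting material
3 | lithium ethoxyacetylide (not isolated) | CCOC#C[Li] | intermediate
4 | 1-ethoxy-5-methylhex-4-en-1-yne | CCOC#CCC=C(C)C | intermediate
5 | 3-ethoxy-2-(3-methylbut-2-en-1-yl)cyclobut-2-en-1-one | O=C1CC(OCC)=C1CC=C(C)C | intermediate
6 | 3-hydroxy-2-(3-methylbut-2-en-1-yl)cyclobut-2-en-1-one | O=C1CC(O)=C1CC=C(C)C | intermediate
7 | methyl (3R)-3-hydroxybutanoate | C[C@@H](O)CC(=O)OC | starting material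
8 | dilithium alkoxide enolate of 7 (not isolated) | C[C@@H]([O-])C=C([O-])OC.[Li+].[Li+] | intermediate
9 | methyl (2R,3R)-3-hydroxy-2-methylbutanoate | C[C@@H](O)[C@@H](C)C(=O)OC | intermediate
10 | [(2R,3R)-4-methoxy-3-methyl-4-oxobutan-2-yl]oxytriphenylphosphonium 2-(3-methylbut-2-en-1-yl)-3-oxocyclobut-1-en-1-olate (not isolated) | C[C@@H](O[P+](c1ccccc1)(c1ccccc1)c1ccccc1)[C@@H](C)C(=O)OC.[O-]C1=C(CC=C(C)C)C(=O)C1 | intermediate
11 | methyl (2R,3S)-2-methyl-3-{[2-(3-methylbut-2-en-1-yl)-3-oxocyclobut-1-en-1-yl]oxy}butanoate | O=C1CC(O[C@@H](C)[C@@H](C)C(=O)OC)=C1CC=C(C)C | intermediate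
12 | (4S)-4-benzyl-1,3-oxazolidin-2-one | O=C1N[C@@H](Cc2ccccc2)CO1 | starting material
13 | heptanoyl chloride | CCCCCCC(=O)Cl | starting material
14 | N-lithio derivative of 12 (not isolated) | O=C1N([Li])[C@@H](Cc2ccccc2)CO1 | intermediate
15 | (4S)-4-benzyl-3-heptanoyl-1,3-oxazolidin-2-one | CCCCCCC(=O)N1[C@@H](Cc2ccccc2)COC1=O | intermediate
16 | tert-butyl bromoacetate | CC(C)(C)OC(=O)CBr | starting material
17 | sodium (Z)-enolate of 15 (not isolated) | CCCCC/C=C(\[O-])N1[C@@H](Cc2ccccc2)COC1=O.[Na+] | intermediate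
18 | tert-butyl (3R)-3-{[(4S)-4-benzyl-2-oxo-1,3-oxazolidin-3-yl]carbonyl}octanoate | CCCCC[C@H](CC(=O)OC(C)(C)C)C(=O)N1[C@@H](Cc2ccccc2)COC1=O | intermediate
19 | 4-tert-butyl 1-methyl (2R)-2-pentylbutanedioate | CCCCC[C@H](CC(=O)OC(C)(C)C)C(=O)OC | intermediate
20 | lithium enolate of tert-butyl (3R)-3-(dibromoacetyl)octanoate (not isolated) | CCCCC[C@H](CC(=O)OC(C)(C)C)C([O-])=C(Br)Br.[Li+] | intermediate
21 | lithium 2-[(3R)-1-tert-butoxy-1-oxooctan-3-yl]ethyn-1-olate (not isolated) | CCCCC[C@H](CC(=O)OC(C)(C)C)C#C[O-].[Li+] | intermediate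
22 | tert-butyl (3R)-3-{[tri(propan-2-yl)silyl]oxyethynyl}octanoate | CCCCC[C@H](CC(=O)OC(C)(C)C)C#CO[Si](C(C)C)(C(C)C)C(C)C | intermediate
23 | methyl (2R,3S)-2-methyl-3-{[3-(3-methylbut-2-en-1-yl)-4-oxobuta-1,3-dien-2-yl]oxy}butanoate, the vinylketene (not isolated) | O=C=C(CC=C(C)C)C(=C)O[C@@H](C)[C@@H](C)C(=O)OC | intermediate
24 | tert-butyl (3R)-3-{3-[1-{[(2S,3R)-4-methoxy-3-methyl-4-oxobutan-2-yl]oxy}ethenyl]-3-(3-methylbut-2-en-1-yl)-4-oxo-2-[(triisopropylsilyl)oxy]cyclobut-1-en-1-yl}octanoate, both epimers at the quaternary ring carbon (not isolated) | O=C1C([C@H](CCCCC)CC(=O)OC(C)(C)C)=C(O[Si](C(C)C)(C(C)C)C(C)C)C1(CC=C(C)C)C(=C)O[C@@H](C)[C@@H](C)C(=O)OC | intermediate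
25 | dienylketene from ring opening of 24, ketene and alkoxyvinyl arms cis on the central double bond (not isolated) | O=C=C([C@H](CCCCC)CC(=O)OC(C)(C)C)/C(O[Si](C(C)C)(C(C)C)C(C)C)=C(/CC=C(C)C)C(=C)O[C@@H](C)[C@@H](C)C(=O)OC | intermediate
26 | tert-butyl (3R)-3-{4-{[(2S,3R)-4-methoxy-3-methyl-4-oxobutan-2-yl]oxy}-3-(3-methylbut-2-en-1-yl)-6-oxo-2-[(triisopropylsilyl)oxy]cyclohexa-1,3-dien-1-yl}octanoate (not isolated) | O=C1CC(O[C@@H](C)[C@@H](C)C(=O)OC)=C(CC=C(C)C)C(O[Si](C(C)C)(C(C)C)C(C)C)=C1[C@H](CCCCC)CC(=O)OC(C)(C)C | intermediate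
27 | methyl (2R,3S)-3-{4-[(3R)-1-tert-butoxy-1-oxooctan-3-yl]-5-hydroxy-2-(3-methylbut-2-en-1-yl)-3-[(triisopropylsilyl)oxy]phenoxy}-2-methylbutanoate | CCCCC[C@H](CC(=O)OC(C)(C)C)c1c(O)cc(O[C@@H](C)[C@@H](C)C(=O)OC)c(CC=C(C)C)c1O[Si](C(C)C)(C(C)C)C(C)C | intermediate
28 | trimethylstannyl ester of acid 29 (not isolated) | CCCCC[C@H](CC(=O)OC(C)(C)C)c1c(O)cc(O[C@@H](C)[C@@H](C)C(=O)O[Sn](C)(C)C)c(CC=C(C)C)c1O[Si](C(C)C)(C(C)C)C(C)C | intermediate
29 | (2R,3S)-3-{4-[(3R)-1-tert-butoxy-1-oxooctan-3-yl]-5-hydroxy-2-(3-methylbut-2-en-1-yl)-3-[(triisopropylsilyl)oxy]phenoxy}-2-methylbutanoic acid | CCCCC[C@H](CC(=O)OC(C)(C)C)c1c(O)cc(O[C@@H](C)[C@@H](C)C(=O)O)c(CC=C(C)C)c1O[Si](C(C)C)(C(C)C)C(C)C | intermediate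
30 | mixed anhydride of acid 29 and trifluoroacetic acid (not isolated) | CCCCC[C@H](CC(=O)OC(C)(C)C)c1c(O)cc(O[C@@H](C)[C@@H](C)C(=O)OC(=O)C(F)(F)F)c(CC=C(C)C)c1O[Si](C(C)C)(C(C)C)C(C)C | intermediate
31 | tert-butyl (3R)-3-{(2S,3R)-5-hydroxy-2,3-dimethyl-8-(3-methylbut-2-en-1-yl)-4-oxo-7-[(triisopropylsilyl)oxy]-3,4-dihydro-2H-chromen-6-yl}octanoate | CCCCC[C@H](CC(=O)OC(C)(C)C)c1c(O)c2c(c(CC=C(C)C)c1O[Si](C(C)C)(C(C)C)C(C)C)O[C@@H](C)[C@@H](C)C2=O | intermediate
32 | tert-butyl (3R)-3-[(2S,3R)-5,7-dihydroxy-2,3-dimethyl-8-(3-methylbut-2-en-1-yl)-4-oxo-3,4-dihydro-2H-chromen-6-yl]octanoate | CCCCC[C@H](CC(=O)OC(C)(C)C)c1c(O)c2c(c(CC=C(C)C)c1O)O[C@@H](C)[C@@H](C)C2=O | intermediate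
33 | tert-butyl (3R)-3-[(2S,3R)-5-hydroxy-7-methoxy-2,3-dimethyl-8-(3-methylbut-2-en-1-yl)-4-oxo-3,4-dihydro-2H-chromen-6-yl]octanoate | CCCCC[C@H](CC(=O)OC(C)(C)C)c1c(O)c2c(c(CC=C(C)C)c1OC)O[C@@H](C)[C@@H](C)C2=O | intermediate
34 | (3R)-3-[(2S,3R)-5-hydroxy-7-methoxy-2,3-dimethyl-8-(3-methylbut-2-en-1-yl)-4-oxo-3,4-dihydro-2H-chromen-6-yl]octanoic acid | CCCCC[C@H](CC(=O)O)c1c(O)c2c(c(CC=C(C)C)c1OC)O[C@@H](C)[C@@H](C)C2=O | target

**Step count and risks**

Total step count: 15. Longest linear sequence: 10 steps (steps 1, 2, 3, 5 and 10–15 from ethoxyacetylene; equally steps 6–9 and 10–15 from the oxazolidinone).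

The three steps most likely to fail:

Step 10. The alkoxy group makes the cyclobutenone a vinylogous ester, so the first ring opening may be slow. At the temperature then needed the vinylketene may dimerise or acylate the product phenol, and the siloxyalkyne may rearrange to a silylketene before it is captured. The fallback sets out from 11 and 22 and comes back at 27. It generates the vinylketene photochemically: irradiation of 11 with 22 (medium-pressure Hg lamp, Vycor filter, CH2Cl2, rt) should open the four-membered ring at ambient temperature. The [2+2] adduct 24 is then isolated and heated on its own in toluene at 80 °C, where only the easier second ring opening and the 6π closure remain. This two-stage sequence makes no compound outside the list (F0).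

Step 9. Attack of the alkyllithium on the tert-butyl ester, incomplete carbenoid rearrangement, or silylation of the ynolate on carbon could erode the yield. The fallback sets out from 19 and comes back at 22; it builds the alkyne first and oxidises it afterwards. Reduction with i-Bu2AlH (CH2Cl2, −78 °C) should take the methyl ester selectively to tert-butyl (3R)-3-formyloctanoate F1. Ohira–Bestmann homologation (dimethyl (1-diazo-2-oxopropyl)phosphonate, K2CO3, MeOH, 0 °C) gives tert-butyl (3R)-3-ethynyloctanoate F2. Deprotonation with LiN(SiMe3)2, oxygen transfer from LiOOtBu to the lithium acetylide (THF, −78 → 0 °C) and silylation of the resulting ynolate 21 with iPr3SiOTf return 22.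

Step 5. E2 loss of the activated oxyphosphonium group to give methyl angelate, or alkylation of the dione on carbon, could compete with etherification. The fallback sets out from 5 and comes back at 11, bypassing steps 3 to 5. It forms the enol ether through the alcohol oxygen with retention, which calls for the syn alcohol. Evans syn aldol reaction of commercially available (4R)-4-benzyl-3-propanoyl-1,3-oxazolidin-2-one (Bu2BOTf, Et3N, CH2Cl2, −78 °C; acetaldehyde) gives (4R)-4-benzyl-3-[(2R,3S)-3-hydroxy-2-methylbutanoyl]-1,3-oxazolidin-2-one F3. MeMgBr in MeOH gives methyl (2R,3S)-3-hydroxy-2-methylbutanoate F4. Acid-catalysed alkoxy exchange on the vinylogous ester 5 (F4, cat. camphorsulfonic acid, toluene, 40 °C, ethanol removed under reduced pressure) then gives 11.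

Further compounds
F0 | step 10 | none | none
F1 | step 9 | tert-butyl (3R)-3-formyloctanoate | CCCCC[C@H](CC(=O)OC(C)(C)C)C=O
F2 | step 9 | tert-butyl (3R)-3-ethynyloctanoate | CCCCC[C@H](CC(=O)OC(C)(C)C)C#C
F3 | step 5 | (4R)-4-benzyl-3-[(2R,3S)-3-hydroxy-2-methylbutanoyl]-1,3-oxazolidin-2-one | C[C@H](O)[C@@H](C)C(=O)N1[C@H](Cc2ccccc2)COC1=O
F4 | step 5 | methyl (2R,3S)-3-hydroxy-2-methylbutanoate | C[C@H](O)[C@@H](C)C(=O)OC
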